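**Assumption:** the target, 5,7,8-trimethoxy-2-(2,3,4,5-tetramethoxyphenyl)-4H-chromen-4-one, has no stereocentre, so "single enantiomer" means the one achiral compound; 1,2,3,4-tetramethoxybenzene and 2'-hydroxy-3',4',6'-trimethoxyacetophenone are taken as catalogue chemicals.

## Retrosynthetic overview

- Open the pyranone ring at O1–C2 and remove the C2=C3 unsaturation: flavone ⇒ 2'-hydroxychalcone (oxidative cyclisation).
- Cut the chalcone Cα=Cβ bond (Claisen–Schmidt): ⇒ 2'-hydroxy-3',4',6'-trimethoxyacetophenone + 2,3,4,5-tetramethoxybenzaldehyde.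
- Cut the aryl–CHO bond (ortho-lithiation, DMF): ⇒ 1,2,3,4-tetramethoxybenzene.
- Ring order: both benzene rings are bought fully methoxylated; only the pyranone C-ring is built, in the last step.

## Route

**Step 1**
Reactants: 1 1,2,3,4-tetramethoxybenzene
Product: 4 2,3,4,5-tetramethoxybenzaldehyde, via aryllithium 2 (not isolated), via lithium hemiaminal alkoxide 3 (not isolated)
Conditions: n-BuLi (1.2 equiv), TMEDA (1.2 equiv), THF, 0 °C to rt, 2 h; DMF (2 equiv), 0 °C to rt; then H2O
Reagents that add atoms: N,N-dimethylformamide, CN(C)C=O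
Why: Directed ortho-metalation puts lithium next to a methoxy group at the only kind of free ring position (C5 and C6 are equivalent), and DMF formylation stops at the tetrahedral alkoxide 3, which gives the aldehyde only on aqueous work-up; no stereocentre is formed in the product.

**Step 2**
Reactants: 4 2,3,4,5-tetramethoxybenzaldehyde; 5 2'-hydroxy-3',4',6'-trimethoxyacetophenone
Product: 7 (E)-1-(2-hydroxy-3,4,6-trimethoxyphenyl)-3-(2,3,4,5-tetramethoxyphenyl)prop-2-en-1-one, via aldol adduct 6 (not isolated)
Conditions: KOH (50% aq., 10 equiv), EtOH, rt, 48 h; then 2 M HCl to pH 3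
Reagents that add atoms: none
Why: Claisen–Schmidt (crossed aldol) condensation, in which the enolate of 5 can only add to the non-enolisable aldehyde 4 and E1cB loss of water from 6 gives the conjugated E-enone under thermodynamic control, the methyl ethers being inert to KOH.

**Step 3**
Reactants: 7 (E)-1-(2-hydroxy-3,4,6-trimethoxyphenyl)-3-(2,3,4,5-tetramethoxyphenyl)prop-2-en-1-one
Product: 9 5,7,8-trimethoxy-2-(2,3,4,5-tetramethoxyphenyl)-4H-chromen-4-one, via flavanone 8 (not isolated)
Conditions: I2 (10 mol %), DMSO, 120 °C, 3 h; aq. Na2S2O3 work-up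
Reagents that add atoms: none
Why: Iodine-catalysed oxidative cyclisation of a 2'-hydroxychalcone, in which 6-endo oxa-Michael closure gives flavanone 8 and its C2–C3 bond is then dehydrogenated with DMSO as terminal oxidant, which removes the transient C-2 stereocentre and leaves the achiral flavone.

## Compound list

1 | 1,2,3,4-tetramethoxybenzene | COc1ccc(OC)c(OC)c1OC | starting material
2 | (2,3,4,5-tetramethoxyphenyl)lithium, formed in situ | [Li]c1cc(OC)c(OC)c(OC)c1OC | intermediate
3 | lithium (dimethylamino)(2,3,4,5-tetramethoxyphenyl)methanolate, racemic, formed in situ | CN(C)C([O-])c1cc(OC)c(OC)c(OC)c1OC.[Li+] | intermediate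
4 | 2,3,4,5-tetramethoxybenzaldehyde | O=Cc1cc(OC)c(OC)c(OC)c1OC | intermediate
5 | 2'-hydroxy-3',4',6'-trimethoxyacetophenone, i.e. 1-(2-hydroxy-3,4,6-trimethoxyphenyl)ethan-1-one | CC(=O)c1c(O)c(OC)c(OC)cc1OC | starting material
6 | 3-hydroxy-1-(2-hydroxy-3,4,6-trimethoxyphenyl)-3-(2,3,4,5-tetramethoxyphenyl)propan-1-one, racemic, formed in situ | O=C(CC(O)c1cc(OC)c(OC)c(OC)c1OC)c1c(O)c(OC)c(OC)cc1OC | intermediate
7 | (E)-1-(2-hydroxy-3,4,6-trimethoxyphenyl)-3-(2,3,4,5-tetramethoxyphenyl)prop-2-en-1-one (2'-hydroxy-2,3,3',4,4',5,6'-heptamethoxychalcone) | COc1cc(/C=C/C(=O)c2c(O)c(OC)c(OC)cc2OC)c(OC)c(OC)c1OC | intermediate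
8 | 5,7,8-trimethoxy-2-(2,3,4,5-tetramethoxyphenyl)chroman-4-one, racemic, formed in situ | COc1cc(C2CC(=O)c3c(OC)cc(OC)c(OC)c3O2)c(OC)c(OC)c1OC | intermediate
9 | 5,7,8-trimethoxy-2-(2,3,4,5-tetramethoxyphenyl)-4H-chromen-4-one (5,7,8,2',3',4',5'-heptamethoxyflavone), achiral | COc1cc(-c2cc(=O)c3c(OC)cc(OC)c(OC)c3o2)c(OC)c(OC)c1OC | target

## Summary

Total step count: 3.
Longest linear sequence: 3 steps (1 → 4 → 7 → 9).

## Steps most likely to fail, with fallbacks

**Step 1 (lithiation and formylation).** The risk is incomplete metalation or attack of n-BuLi on a methyl ether. The fallback sets out from 1 and comes back at 4, and swaps carbanion chemistry for electrophilic aromatic substitution (Rieche formylation). Treating 1 with dichloromethyl methyl ether and TiCl4 in CH2Cl2 at 0 °C gives 1-[chloro(methoxy)methyl]-2,3,4,5-tetramethoxybenzene F1, which is not isolated. Water at work-up hydrolyses it to 4.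

**Step 2 (Claisen–Schmidt condensation).** The acetophenone is flanked on both sides and its phenoxide deactivates the enolate, so the aldol can be slow and Cannizzaro reaction of 4 can compete. Partial closure to flavanone 8 is harmless, because step 3 converts it as well. The fallback sets out from 4 and 5 and comes back at 9, bypassing 7 by a Baker–Venkataraman sequence that needs no oxidation. Pinnick oxidation of 4 (NaClO2, NaH2PO4, 2-methyl-2-butene, t-BuOH/H2O) gives 2,3,4,5-tetramethoxybenzoic acid F2. Oxalyl chloride with catalytic DMF in CH2Cl2 turns it into 2,3,4,5-tetramethoxybenzoyl chloride F3. Acylation of phenol 5 in pyridine with DMAP gives 2-acetyl-3,5,6-trimethoxyphenyl 2,3,4,5-tetramethoxybenzoate F4. KOH in pyridine at 50 °C shifts the aroyl group to carbon and gives 1-(2-hydroxy-3,4,6-trimethoxyphenyl)-3-(2,3,4,5-tetramethoxyphenyl)propane-1,3-dione F5. Catalytic H2SO4 in AcOH at 100 °C cyclodehydrates F5 to 9.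

**Step 3 (I2/DMSO oxidative cyclisation).** The risks are cleavage of the 5-OMe group peri to the carbonyl, iodination at the free C-6 of the electron-rich A-ring, and a stall at the flavanone. The fallback sets out from 7 and comes back at 9 by a stepwise, iodine-free sequence. Chalcone 7 is isomerised to flavanone 8 with NaOAc in refluxing EtOH, and 8 is isolated. DDQ (1.5 equiv) in refluxing dioxane then dehydrogenates it by hydride abstraction to 9. New compounds on its way: none F0. The Baker–Venkataraman sequence above is a second way round this step.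

## Further compounds

F1 | step 1 | 1-[chloro(methoxy)methyl]-2,3,4,5-tetramethoxybenzene, racemic | COC(Cl)c1cc(OC)c(OC)c(OC)c1OC
F2 | step 2 | 2,3,4,5-tetramethoxybenzoic acid | OC(=O)c1cc(OC)c(OC)c(OC)c1OC
F3 | step 2 | 2,3,4,5-tetramethoxybenzoyl chloride | ClC(=O)c1cc(OC)c(OC)c(OC)c1OC
F4 | step 2 | 2-acetyl-3,5,6-trimethoxyphenyl 2,3,4,5-tetramethoxybenzoate | CC(=O)c1c(OC(=O)c2cc(OC)c(OC)c(OC)c2OC)c(OC)c(OC)cc1OC
F5 | step 2 | 1-(2-hydroxy-3,4,6-trimethoxyphenyl)-3-(2,3,4,5-tetramethoxyphenyl)propane-1,3-dione | O=C(CC(=O)c1cc(OC)c(OC)c(OC)c1OC)c1c(O)c(OC)c(OC)cc1OC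
F0 | step 3 | none | none
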